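All constants were set for the occasion; the result is computed.

Slowness was what I looked at first. In these flasks starting material becomes intermediate under the free catalyst, intermediate becomes target under the second catalyst, and the run may well stop with neither step through.

common to all: starting material 0.050 M; free catalyst 1.0 mM; second catalyst 8.0 mM; time 25 h

| charge | reagent |
|---|---|
| ochre | 0.100 M |
| blue | 0.150 M |

    starting material + free catalyst → free catalyst + intermediate (k1 = 103 /M/h)
    reagent + second catalyst + intermediate → second catalyst + target (k2 = 53.6 /M²/h)
    free catalyst ⇌ dormant form (K3 = 0.644, k3 = 0.0265 /h)
    2 starting material → self-condensation product (k4 = 0.00126 /M/h)

- in percentages every species weighs as the starting material in it: one self-condensation product counts as two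
- a step written with two of one species runs at k times the square of its concentration and takes two of it each time
- run time (ochre): 25 h

- which of these there is most of at the end, counted by the starting material in it, ochre (target / intermediate / starting material)
- which of these there is most of at the end, counted by the starting material in it, blue (target / intermediate / starting material)
- final amount of the leader among these, as a percentage of the starting material charged, in ochre
- final amount of the leader among these, as a percentage of the starting material charged, in blue

I turned the constants into half-lives at the charged amounts, fastest first, and counted every amount as a fraction of the starting material charged.

Making intermediate, catalyst whole: 6.73 h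
Free catalyst relaxing towards dormant form: 10.2 h
Draining intermediate, blue: 10.8 h
Draining intermediate, ochre: 16 h
The run: 25 h
Self-condensation: 7940 h

Self-condensation is far slower than the run, so I dropped it. The catalyst relaxes faster than the run, so the free catalyst slides during the run towards 60.8% of its charge, and making must be counted on that falling amount. Integrating it gave the making count, m = 2.05, the same in both flasks.

The quantity that separates the flasks is the drain count d: the second constant times reagent times second catalyst times the time, which is the number of intermediate lifetimes the run holds. I held the reagent at its charge, a pseudo-first-order view, though in ochre complete conversion would cost half of it. Then:

intermediate = m/(m − d) · (exp(−d) − exp(−m))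
target = 1 − exp(−m) − intermediate

Ochre: d = 1.07, intermediate 44.8%, target 42.4%.
Blue: d = 1.61, intermediate 33.2%, target 54.0%.

The forecast named the same leaders, intermediate in ochre at 46.9% and target in blue at 52.2%, “Stepping through in 5 h Simpson steps”. Its ochre figure is higher than mine, and its blue figure lower.

The simulation gave intermediate at 46.8% in ochre and target at 52.3% in blue. Ochre ended with 79.8% of its reagent, and d on that end amount is 0.856, against 1.07 on the charge. The ochre leader depends on m as well as on d, and one neighbour of ochre moves d. The neighbour of ochre with 0.020 M of second catalyst has d = 2.68, which gives intermediate 19.6% and target 67.5%. Computed, that neighbour ended with 63.1% of target and 24.0% of intermediate.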